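The constants are unknown, so Ann and Ben argue from two runs. Dawn is the flask asked about, and winter had twice its [starting material].

| flask | starting material | first nucleophile | second nucleophile | remark | time |
|---|---|---|---|---|---|
| dawn | 0.020 M | 0.014 M | 0.040 M | the very flask that is asked about, followed so far |  |
| winter | 0.040 M | 0.014 M | 0.040 M | run made earlier |  |
| flask | 0.020 M | 0.0140 M | 0.0400 M |  | 15 h |

| run | time / h | target / % |
|---|---|---|
| dawn | 2.00 | 9.6 |
| dawn | 5.00 | 16.4 |
| dawn | 10.0 | 18.9 |
| dawn | 15.0 | 18.3 |
| winter | 0.500 | 3.0 |
| winter | 1.00 | 4.4 |
| winter | 2.50 | 7.6 |
| winter | 6.00 | 7.4 |

(standard deviation of a reading: 1 percentage point)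

- Wednesday's: at 15 h add starting material, 50.0 % of the amount charged, then wait 30 h
- Thursday's: at 15 h take out 90 % of the target then present, then wait 30 h
- Tuesday's: at 15 h add second nucleophile, 50.0 % of the amount charged, then wait 30 h
- Saturday's: change nothing and wait 30 h more

- target, in percent of the starting material first charged, at 15 h
- the option that brings most further target ("none" if no option brings more than 2 percentage points) (Wednesday's / Thursday's / Tuesday's / Saturday's / none)
- target present, with what was taken out counted in, in percent of the starting material first charged, after Thursday's
- target present, with what was taken out counted in, in percent of the starting material first charged, after Tuesday's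

- target taken out counts as made
- additions bring no volume worth counting

Both write the balance of the first nucleophile, the reagent charged in the smaller amount. In dawn the readings peak at 18.9 %, so 27.0 % of the charged first nucleophile stands as target. Call this the nucleophile share, [target] at the plateau over [first nucleophile] charged, or the yield on first nucleophile. Winter reads 21.7 %.

Ann stresses the likeness. The plateau reads 0.00378 M in dawn and 0.00304 M in winter, although winter had more starting material. She therefore takes the first nucleophile as the reagent that ends the rise.

Ben asks where the other 73.0 % of it went, since no reading shows it. He reads the stop in dawn as the end of the starting material, with first nucleophile still free. Wednesday's adds 50.0 % of the charge, and at the yield of dawn's peak reading he reckons that as 9.4 percentage points, above the margin of 2 points.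

The forecast is Ann's: 18.5 % now, best option none, 18.5 % after Thursday's and 18.7 % after Tuesday's. Its ground is that “the first nucleophile is essentially gone”.

The flask gives 18.7 % at 15 h, 18.7 % after Thursday's and 18.7 % after Tuesday's. The best option is none, with Wednesday's bringing 1.8 points, just under the margin.

    second nucleophile → decomposed reagent (k = 2.73 × 10⁻⁴ s⁻¹)
    starting material → intermediate (k = 9.31 × 10⁻⁵ s⁻¹)
    intermediate → solvolysis product (k = 1.41 × 10⁻⁴ s⁻¹)
    starting material + target → side product (k = 0.0177 L mol⁻¹ s⁻¹)
    second nucleophile + intermediate → other capture product (k = 0.223 L mol⁻¹ s⁻¹)
    first nucleophile + intermediate → target (k = 0.173 L mol⁻¹ s⁻¹)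

Ann's numbers stand, but the stop is Ben's: at 15.0 h this flask holds 0.032 % of its starting material and 39 % of its first nucleophile. In this flask the nucleophile share is 26.7 %, and side product, each holding one target, accounts for 34.0 % of the first nucleophile charged. Ann's spent first nucleophile appears in the neighbour with 0.0056 M of it, which keeps 1.8 % of its charge at a share of 39.4 %. In this flask, with starting material as charged, target has a half-life of 0.54 h by the path to side product, shorter than the 2.1 h of starting material going to intermediate at 0.592 h. At that time target, each step taken net, is made 2.50 times faster than it is used up.

(The runs are simulated with constants of no real substance, noise included.)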